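**Retrosynthetic overview**

- Numbering: the cycloheptane (ring A) is C1 (carbinol carrying the crotonoyl chain C2–C4), C5 (isovalerate), C6 (lactone O–CH), C7 (ring fusion), C8 (CH2), C9 (CHOH), C10 (CHMe); the lactone (ring B) adds C11 (α), C12 (C=O), C13 (=CH2); C8′ is an extra carboxyl carbon on C8.
- Feature: C8 is the only unsubstituted carbon of ring A and is bonded to C7, the β-carbon of the acrylate unit C7–C11(=C13)–C12. C7–C8 is therefore cut to a C8 radical (from the C8′ N-acyloxyphthalimide) and a C6-bound butenolide C7=C11 with PhSO2 on C13; 7-exo addition and loss of PhSO2 give ring A, the cis fusion and the C13 methylene together.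
- Ring order: ring B first, by ring-closing metathesis of the C6 ester of 2-(phenylsulfonylmethyl)acrylic acid with the C7 vinyl group; ring A second, by the radical step.
- Open chain: C9/C10 by (Z)-crotylboration, C5/C6 by (Z)-γ-alkoxyallylboration of a 2-substituted acrolein, C1 by hydroxyl-directed epoxidation, and the C2 oxygen by aryloxide opening of that epoxide.
- After ring closure: C2 is unmasked, oxidized, propenylated (Nozaki–Hiyama–Kishi) and oxidized to the enone; the silyl ethers are removed last.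

Key step: step 17

Assumption: 3-[(4-methoxybenzyl)oxy]propanal (1) and allyl methoxymethyl ether (11) are treated as catalogue compounds, and (E)-1-bromoprop-1-ene (34) is used as the pure trans isomer.

Abbreviations: PMB = 4-methoxybenzyl, PMP = 4-methoxyphenyl, MOM = methoxymethyl, TBS = tert-butyldimethylsilyl, TES = triethylsilyl, Ipc = isopinocampheyl (from (+)-α-pinene).

**Route**

Step 1
Reactants: 1 3-[(4-methoxybenzyl)oxy]propanal; 2 cis-but-2-ene
Product: 5 (3R,4R)-1-[(4-methoxybenzyl)oxy]-4-methylhex-5-en-3-ol, via (Z)-crotyldiisopinocampheylborane 3 (not isolated), via diisopinocampheylborinate 4 (not isolated)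
Conditions: 2, KOt-Bu, n-BuLi, THF, −78 to −45 °C; (−)-Ipc2BOMe, −78 °C; BF3·OEt2; 1, −78 °C; NaOH, H2O2, rt
Reagents that add atoms: none
Why: Brown (Z)-crotylboration through a closed chair transition state should give the syn C9/C10 pair, and the isopinocampheyl groups of the (+)-α-pinene series should direct the crotyl group to the Si face of the aldehyde, so that C9 (hydroxyl) and C10 (methyl) are both set by the reagent.

Step 2
Reactants: 5 (3R,4R)-1-[(4-methoxybenzyl)oxy]-4-methylhex-5-en-3-ol
Product: 6 TBS ether of 5 (C9–OTBS)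
Conditions: TBSCl, imidazole, DMF, rt
Reagents that add atoms: tert-butyldimethylsilyl chloride, CC(C)(C)[Si](C)(C)Cl
Why: Standard silylation of the secondary alcohol should give the C9 ether that is kept until the last step.

Step 3
Reactants: 6 TBS ether of 5
Product: 8 (3R,4R)-4-(tert-butyldimethylsilyloxy)-6-[(4-methoxybenzyl)oxy]-3-methylhexan-1-ol, via B-alkyl-9-borabicyclononane 7 (not isolated)
Conditions: 9-BBN, THF, 0 °C to rt; NaOH, H2O2
Reagents that add atoms: hydrogen peroxide, OO
Why: Anti-Markovnikov hydroboration–oxidation of the terminal alkene should place the hydroxyl on the terminal carbon (the future C5) without touching C10.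

Step 4
Reactants: 8 (3R,4R)-4-(tert-butyldimethylsilyloxy)-6-[(4-methoxybenzyl)oxy]-3-methylhexan-1-ol
Product: 9 (3R,4R)-4-(tert-butyldimethylsilyloxy)-6-[(4-methoxybenzyl)oxy]-3-methylhexanal
Conditions: TEMPO (10 mol %), PhI(OAc)2, CH2Cl2, rt
Reagents that add atoms: none
Why: Oxoammonium oxidation of the primary alcohol should stop at the aldehyde, whose α-carbon (C1) is a CH2 so that the β-stereocenter C10 is not at risk.

Step 5
Reactants: 9 (3R,4R)-4-(tert-butyldimethylsilyloxy)-6-[(4-methoxybenzyl)oxy]-3-methylhexanal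
Product: 10 (3R,4R)-4-(tert-butyldimethylsilyloxy)-6-[(4-methoxybenzyl)oxy]-3-methyl-2-methylidenehexanal
Conditions: aqueous HCHO, pyrrolidine (10 mol %), propionic acid (10 mol %), i-PrOH, 45 °C
Reagents that add atoms: formaldehyde, C=O
Why: Amine-catalysed α-methylenation (Mannich condensation and elimination) of a β-branched aldehyde should give the 2-substituted acrolein in which C1 carries the C2 methylene and C5 is the aldehyde carbon.

Step 6
Reactants: 10 the 2-substituted acrolein; 11 allyl methoxymethyl ether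
Product: 14 (3R,4R,6R,7R)-7-(tert-butyldimethylsilyloxy)-9-[(4-methoxybenzyl)oxy]-3-(methoxymethoxy)-6-methyl-5-methylidenenon-1-en-4-ol, via (Z)-3-(methoxymethoxy)allyldiisopinocampheylborane 12 (not isolated), via diisopinocampheylborinate 13 (not isolated)
Conditions: 11, s-BuLi, THF, −78 °C; (−)-Ipc2BOMe; BF3·OEt2; 10, −78 °C; NaOH, H2O2, rt
Reagents that add atoms: none
Why: Brown (Z)-γ-alkoxyallylboration should add 1,2 to the enal through a chair transition state, giving the syn C5–OH/C6–OMOM pair with the face chosen by the isopinocampheyl groups, the remote C10 center having little say.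

Step 7
Reactants: 14 the allylic alcohol (C5–OH, C1=C2)
Product: 15 (1S,2R)-1-{(2R)-2-[(2S,3R)-3-(tert-butyldimethylsilyloxy)-5-[(4-methoxybenzyl)oxy]pentan-2-yl]oxiran-2-yl}-2-(methoxymethoxy)but-3-en-1-ol
Conditions: VO(acac)2 (5 mol %), t-BuOOH, CH2Cl2, 0 °C to rt
Reagents that add atoms: tert-butyl hydroperoxide, CC(C)(C)OO
Why: Hydroxyl-directed vanadium-catalysed epoxidation should oxidize only the allylic C1=C2 bond and, because the C10 branch on C1 forces the C6 substituent of the bound carbinol out of the alkene plane (A(1,2) strain), give the erythro epoxy alcohol, which sets C1 from C5.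

Step 8
Reactants: 15 the erythro epoxy alcohol
Product: 16 diol with C2–OPMP, C1–OH, C5–OH, C6–OMOM, C7 vinyl, C9–OTBS, C8′–OPMB (C1 R, C5 S, C6 R, C9 R, C10 S)
Conditions: 4-methoxyphenol, Cs2CO3 (20 mol %), DMF, 80 °C
Reagents that add atoms: 4-methoxyphenol, COc1ccc(O)cc1
Why: Aryloxide opening of the 2,2-disubstituted epoxide by SN2 attack at its CH2 carbon (C2) under catalytic base should install the C2 oxygen as an aryl ether and free the tertiary C1 hydroxyl without touching C1 or provoking Payne rearrangement.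

Step 9
Reactants: 16 the diol; 17 isovaleryl chloride
Product: 18 C5 isovalerate of 16 (C1–OH free)
Conditions: 17, pyridine, DMAP (10 mol %), CH2Cl2, 0 °C to rt
Reagents that add atoms: none
Why: Acylation should take place at the secondary C5 hydroxyl only, the tertiary C1 hydroxyl being inert to an acid chloride under these conditions.

Step 10
Reactants: 18 C5 isovalerate of 16
Product: 20 allylic alcohol with C6–OH and C1–OTES (C2–OPMP, C5 isovalerate, C9–OTBS, C8′–OPMB), via N-alkoxymethyl bipyridinium triflate 19 (not isolated)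
Conditions: TESOTf (3 equiv), 2,2′-bipyridyl, CH2Cl2, 0 °C; then H2O, rt
Reagents that add atoms: triethylsilyl triflate, CC[Si](CC)(CC)OS(=O)(=O)C(F)(F)F
Why: Silyl triflate–bipyridyl cleavage of the methoxymethyl ether (through a bipyridinium salt that water hydrolyses) should free the C6 hydroxyl without acid while the same reagent silylates the tertiary C1 hydroxyl, which must be masked before C8′ is oxidized and activated because a free C1–OH would close a δ-lactol or δ-lactone onto C8′.

Step 11
Reactants: 21 2-(bromomethyl)acrylic acid; 22 sodium benzenesulfinate (PhSO2Na)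
Product: 23 2-[(phenylsulfonyl)methyl]acrylic acid
Conditions: MeOH, reflux
Reagents that add atoms: none
Why: Sulfinate displaces the allylic bromide (S-alkylation by SN2 or SN2′, both leading to the same product) to give the known allyl sulfone acid.

Step 12
Reactants: 20 the C6 alcohol; 23 2-[(phenylsulfonyl)methyl]acrylic acid
Product: 24 C6 2-[(phenylsulfonyl)methyl]acrylate of 20
Conditions: DIC, DMAP (10 mol %), CH2Cl2, 0 °C
Reagents that add atoms: none
Why: Carbodiimide (Steglich) esterification of the secondary allylic alcohol at low temperature should give the metathesis substrate with retention at C6.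

Step 13
Reactants: 24 the diene ester
Product: 25 5-substituted 3-[(phenylsulfonyl)methyl]furan-2(5H)-one (C6 R; chain carries C5 isovalerate, C1–OTES, C2–OPMP, C9–OTBS, C8′–OPMB)
Conditions: second-generation Grubbs catalyst RuCl2(=CHPh)(SIMes)(PCy3) (10 mol %), toluene (5 mM), 80 °C
Reagents that add atoms: none
Why: Ring-closing metathesis of an α-substituted acrylate with the allylic vinyl group, known for methacrylates of allylic alcohols, should close the five-membered butenolide with loss of ethylene and places PhSO2CH2 on C11.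

Step 14
Reactants: 25 the butenolide
Product: 26 primary alcohol at C8′
Conditions: DDQ, CH2Cl2/pH 7 phosphate buffer, 0 °C
Reagents that add atoms: none
Why: Oxidative cleavage of the benzylic PMB ether by DDQ should leave the aryl (PMP) ether, which has no benzylic hydrogen, and the silyl ethers untouched.

Step 15
Reactants: 26 the C8′ alcohol
Product: 28 carboxylic acid at C8′, via C8′ aldehyde 27 (not isolated)
Conditions: TEMPO (20 mol %), PhI(OAc)2 (2.5 equiv), MeCN/H2O, rt
Reagents that add atoms: water, O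
Why: TEMPO/PhI(OAc)2 oxidation in aqueous acetonitrile should carry the primary alcohol through the aldehyde hydrate to the acid, and with C1 silylated no lactol can intercept the aldehyde.

Step 16
Reactants: 28 the acid; 29 N-hydroxyphthalimide
Product: 30 N-acyloxyphthalimide of 28 (key-step precursor)
Conditions: DIC, CH2Cl2, 0 °C to rt
Reagents that add atoms: none
Why: Carbodiimide coupling with the acidic N-hydroxy imide should give the redox-active ester without amine base, which the γ-acidic sulfonylmethyl butenolide would not tolerate.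

Step 17
Reactants: 30 the N-acyloxyphthalimide
Product: 31 cis-fused cycloheptane α-methylene-γ-butyrolactone with C5 isovalerate, C1–OTES, C2–OPMP, C9–OTBS (C1 R, C5 S, C6 R, C7 S, C9 R, C10 S)
Conditions: Ru(bpy)3(PF6)2 (2 mol %), Hantzsch ester (1.5 equiv, added slowly), degassed CH2Cl2 (2 mM), blue LEDs, rt
Reagents that add atoms: none
Why: Proposed new method: the photoexcited divalent ruthenium complex is reduced by the Hantzsch ester to monovalent ruthenium, which transfers an electron to the N-acyloxyphthalimide; loss of phthalimide anion and CO2 leaves a nucleophilic primary radical at C8 that adds to C7, the β-carbon of the electron-poor butenolide, and the C11 radical so formed (α to the lactone carbonyl, β to sulfur) expels PhSO2, which is reduced to sulfinate, leaving the C13 methylene. The closest known reactions are the photoredox decarboxylative radical conjugate additions of N-acyloxyphthalimides and the radical allylation of alkyl radicals by addition–fragmentation of 2-substituted allyl sulfones; the intramolecular seven-membered version on an endocyclic butenolide acceptor is the untested part. Ring A (C1, C5, C6, C7, C8, C9, C10) closes in the 7-exo-trig mode, with C7 in the new ring and C11 outside it. The new stereocenter C7 is controlled by C6: the five-atom tether C5–C1–C10–C9–C8 hangs from C6 on one face of the flat lactone and can reach C7 only from that face, which gives the cis ring fusion. The step needs ring closure to outrun hydrogen transfer to C8 (from the dihydropyridine or by a 1,5-shift from C5–H or C2–H); this is served by slow addition of the hydrogen donor at high dilution, by the fast and irreversible scission of the C13–S bond, and by the fully substituted C1 and the C9/C10 substituents that favor the folded chain.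

Step 18
Reactants: 31 the bicyclic aryl ether
Product: 32 C2 primary alcohol
Conditions: (NH4)2Ce(NO3)6, pyridine, MeCN/H2O (4:1), 0 °C
Reagents that add atoms: none
Why: Oxidative dearylation of the p-methoxyphenyl ether by tetravalent cerium through the arene radical cation should release the C2 alcohol and benzoquinone, with pyridine buffering the acid so that the TES and TBS ethers and the α-methylene lactone persist.

Step 19
Reactants: 32 the C2 alcohol
Product: 33 C2 aldehyde (C1 S, C5 S, C6 R, C7 S, C9 R, C10 S)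
Conditions: Dess–Martin periodinane, CH2Cl2, rt
Reagents that add atoms: none
Why: Dess–Martin oxidation should convert the neopentyl primary alcohol into the aldehyde, which has no α-hydrogen and cannot form a lactol because C9 is still silylated.

Step 20
Reactants: 33 the C2 aldehyde; 34 (E)-1-bromoprop-1-ene
Product: 36 C2 allylic alcohol (both C2 epimers), via (E)-prop-1-enylchromium dichloride 35 (not isolated)
Conditions: CrCl2 (6 equiv), NiCl2 (2 mol %), DMF, rt; aqueous work-up
Reagents that add atoms: none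
Why: Nozaki–Hiyama–Kishi coupling (nickel-catalysed formation of the alkenylchromium reagent from divalent chromium) should add the propenyl group to the aldehyde with retention of the E geometry and without touching the esters or the α-methylene lactone; the new C2 carbinol center is removed in the next step.

Step 21
Reactants: 36 the C2 allylic alcohol
Product: 37 bis-silylated enone (C1–OTES, C9–OTBS, C2 crotonoyl ketone)
Conditions: Dess–Martin periodinane, CH2Cl2, 0 °C to rt
Reagents that add atoms: none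
Why: Dess–Martin oxidation of the secondary allylic alcohol should give the (E)-enone and converges both C2 epimers.

Step 22
Reactants: 37 the bis-silylated enone
Product: 38 CNP0186412.1 (target; C1 S, C5 S, C6 R, C7 S, C9 R, C10 S)
Conditions: HF·pyridine, pyridine, THF, 0 °C to rt
Reagents that add atoms: none
Why: Buffered fluoride desilylation should remove the tertiary TES and the secondary TBS ether under non-basic conditions that the α-hydroxy enone, the isovalerate and the α-methylene lactone tolerate.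

**Compound list**

1 | 3-[(4-methoxybenzyl)oxy]propanal | COc1ccc(cc1)COCCC=O | starting material
2 | cis-but-2-ene | C/C=C\C | starting material
3 | (Z)-crotyldiisopinocampheylborane (Ipc from (+)-α-pinene) | C/C=C\CB([C@@H]1C[C@@H]2C[C@H]([C@H]1C)C2(C)C)[C@@H]1C[C@@H]2C[C@H]([C@H]1C)C2(C)C | intermediate (not isolated)
4 | diisopinocampheylborinate of 5 | COc1ccc(cc1)COCC[C@@H](OB([C@@H]1C[C@@H]2C[C@H]([C@H]1C)C2(C)C)[C@@H]1C[C@@H]2C[C@H]([C@H]1C)C2(C)C)[C@H](C)C=C | intermediate (not isolated)
5 | (3R,4R)-1-[(4-methoxybenzyl)oxy]-4-methylhex-5-en-3-ol | COc1ccc(cc1)COCC[C@@H](O)[C@H](C)C=C | intermediate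
6 | TBS ether of 5 | COc1ccc(cc1)COCC[C@@H](O[Si](C)(C)C(C)(C)C)[C@H](C)C=C | intermediate
7 | B-alkyl-9-borabicyclo[3.3.1]nonane from 6 | COc1ccc(cc1)COCC[C@@H](O[Si](C)(C)C(C)(C)C)[C@H](C)CCB1C2CCCC1CCC2 | intermediate (not isolated)
8 | (3R,4R)-4-(tert-butyldimethylsilyloxy)-6-[(4-methoxybenzyl)oxy]-3-methylhexan-1-ol | COc1ccc(cc1)COCC[C@@H](O[Si](C)(C)C(C)(C)C)[C@H](C)CCO | intermediate
9 | (3R,4R)-4-(tert-butyldimethylsilyloxy)-6-[(4-methoxybenzyl)oxy]-3-methylhexanal | COc1ccc(cc1)COCC[C@@H](O[Si](C)(C)C(C)(C)C)[C@H](C)CC=O | intermediate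
10 | (3R,4R)-4-(tert-butyldimethylsilyloxy)-6-[(4-methoxybenzyl)oxy]-3-methyl-2-methylidenehexanal | COc1ccc(cc1)COCC[C@@H](O[Si](C)(C)C(C)(C)C)[C@H](C)C(=C)C=O | intermediate
11 | allyl methoxymethyl ether | C=CCOCOC | starting material
12 | [(Z)-3-(methoxymethoxy)allyl]diisopinocampheylborane | COCO/C=C\CB([C@@H]1C[C@@H]2C[C@H]([C@H]1C)C2(C)C)[C@@H]1C[C@@H]2C[C@H]([C@H]1C)C2(C)C | intermediate (not isolated)
13 | diisopinocampheylborinate of 14 | COc1ccc(cc1)COCC[C@@H](O[Si](C)(C)C(C)(C)C)[C@H](C)C(=C)[C@@H](OB([C@@H]1C[C@@H]2C[C@H]([C@H]1C)C2(C)C)[C@@H]1C[C@@H]2C[C@H]([C@H]1C)C2(C)C)[C@H](OCOC)C=C | intermediate (not isolated)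
14 | (3R,4R,6R,7R)-7-(tert-butyldimethylsilyloxy)-9-[(4-methoxybenzyl)oxy]-3-(methoxymethoxy)-6-methyl-5-methylidenenon-1-en-4-ol | COc1ccc(cc1)COCC[C@@H](O[Si](C)(C)C(C)(C)C)[C@H](C)C(=C)[C@@H](O)[C@H](OCOC)C=C | intermediate
15 | erythro epoxy alcohol (C1–C2 epoxide, C5–OH) | COc1ccc(cc1)COCC[C@@H](O[Si](C)(C)C(C)(C)C)[C@H](C)[C@@]1(CO1)[C@@H](O)[C@H](OCOC)C=C | intermediate
16 | diol with C2–OPMP, C1–OH, C5–OH, C6–OMOM | COc1ccc(cc1)COCC[C@@H](O[Si](C)(C)C(C)(C)C)[C@H](C)[C@@](O)(COc1ccc(OC)cc1)[C@@H](O)[C@H](OCOC)C=C | intermediate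
17 | isovaleryl chloride | CC(C)CC(Cl)=O | starting material
18 | C5 isovalerate of 16 | COc1ccc(cc1)COCC[C@@H](O[Si](C)(C)C(C)(C)C)[C@H](C)[C@@](O)(COc1ccc(OC)cc1)[C@@H](OC(=O)CC(C)C)[C@H](OCOC)C=C | intermediate
19 | C6 N-alkoxymethyl-2,2′-bipyridinium triflate with C1–OTES | COc1ccc(cc1)COCC[C@@H](O[Si](C)(C)C(C)(C)C)[C@H](C)[C@@](O[Si](CC)(CC)CC)(COc1ccc(OC)cc1)[C@@H](OC(=O)CC(C)C)[C@H](OC[n+]1ccccc1-c1ccccn1)C=C.[O-]S(=O)(=O)C(F)(F)F | intermediate (not isolated)
20 | C6 alcohol with C1–OTES | COc1ccc(cc1)COCC[C@@H](O[Si](C)(C)C(C)(C)C)[C@H](C)[C@@](O[Si](CC)(CC)CC)(COc1ccc(OC)cc1)[C@@H](OC(=O)CC(C)C)[C@H](O)C=C | intermediate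
21 | 2-(bromomethyl)acrylic acid | OC(=O)C(=C)CBr | starting material
22 | sodium benzenesulfinate | [Na+].[O-]S(=O)c1ccccc1 | starting material
23 | 2-[(phenylsulfonyl)methyl]acrylic acid | OC(=O)C(=C)CS(=O)(=O)c1ccccc1 | intermediate
24 | C6 2-[(phenylsulfonyl)methyl]acrylate | COc1ccc(cc1)COCC[C@@H](O[Si](C)(C)C(C)(C)C)[C@H](C)[C@@](O[Si](CC)(CC)CC)(COc1ccc(OC)cc1)[C@@H](OC(=O)CC(C)C)[C@H](OC(=O)C(=C)CS(=O)(=O)c1ccccc1)C=C | intermediate
25 | 3-[(phenylsulfonyl)methyl]butenolide with C8′–OPMB | COc1ccc(cc1)COCC[C@@H](O[Si](C)(C)C(C)(C)C)[C@H](C)[C@@](O[Si](CC)(CC)CC)(COc1ccc(OC)cc1)[C@@H](OC(=O)CC(C)C)[C@@H]1OC(=O)C(CS(=O)(=O)c2ccccc2)=C1 | intermediate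
26 | C8′ primary alcohol | OCC[C@@H](O[Si](C)(C)C(C)(C)C)[C@H](C)[C@@](O[Si](CC)(CC)CC)(COc1ccc(OC)cc1)[C@@H](OC(=O)CC(C)C)[C@@H]1OC(=O)C(CS(=O)(=O)c2ccccc2)=C1 | intermediate
27 | C8′ aldehyde | O=CC[C@@H](O[Si](C)(C)C(C)(C)C)[C@H](C)[C@@](O[Si](CC)(CC)CC)(COc1ccc(OC)cc1)[C@@H](OC(=O)CC(C)C)[C@@H]1OC(=O)C(CS(=O)(=O)c2ccccc2)=C1 | intermediate (not isolated)
28 | C8′ carboxylic acid | OC(=O)C[C@@H](O[Si](C)(C)C(C)(C)C)[C@H](C)[C@@](O[Si](CC)(CC)CC)(COc1ccc(OC)cc1)[C@@H](OC(=O)CC(C)C)[C@@H]1OC(=O)C(CS(=O)(=O)c2ccccc2)=C1 | intermediate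
29 | N-hydroxyphthalimide | O=C1c2ccccc2C(=O)N1O | starting material
30 | N-acyloxyphthalimide (key-step precursor) | O=C(C[C@@H](O[Si](C)(C)C(C)(C)C)[C@H](C)[C@@](O[Si](CC)(CC)CC)(COc1ccc(OC)cc1)[C@@H](OC(=O)CC(C)C)[C@@H]1OC(=O)C(CS(=O)(=O)c2ccccc2)=C1)ON1C(=O)c2ccccc2C1=O | intermediate
31 | key-step product: bicyclic lactone with C1–OTES, C2–OPMP, C9–OTBS | C=C1C(=O)O[C@@H]2[C@H]1C[C@@H](O[Si](C)(C)C(C)(C)C)[C@H](C)[C@@](O[Si](CC)(CC)CC)(COc1ccc(OC)cc1)[C@H]2OC(=O)CC(C)C | intermediate
32 | C2 primary alcohol | C=C1C(=O)O[C@@H]2[C@H]1C[C@@H](O[Si](C)(C)C(C)(C)C)[C@H](C)[C@@](O[Si](CC)(CC)CC)(CO)[C@H]2OC(=O)CC(C)C | intermediate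
33 | C2 aldehyde | C=C1C(=O)O[C@@H]2[C@H]1C[C@@H](O[Si](C)(C)C(C)(C)C)[C@H](C)[C@@](O[Si](CC)(CC)CC)(C=O)[C@H]2OC(=O)CC(C)C | intermediate
34 | (E)-1-bromoprop-1-ene | C/C=C/Br | starting material
35 | (E)-prop-1-enylchromium dichloride | C/C=C/[Cr](Cl)Cl | intermediate (not isolated)
36 | C2 allylic alcohol (C2 epimers) | C=C1C(=O)O[C@@H]2[C@H]1C[C@@H](O[Si](C)(C)C(C)(C)C)[C@H](C)[C@@](O[Si](CC)(CC)CC)(C(O)/C=C/C)[C@H]2OC(=O)CC(C)C | intermediate
37 | bis-silylated enone | C=C1C(=O)O[C@@H]2[C@H]1C[C@@H](O[Si](C)(C)C(C)(C)C)[C@H](C)[C@@](O[Si](CC)(CC)CC)(C(=O)/C=C/C)[C@H]2OC(=O)CC(C)C | intermediate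
38 | CNP0186412.1 | C=C1C(=O)O[C@@H]2[C@H]1C[C@@H](O)[C@H](C)[C@@](O)(C(=O)/C=C/C)[C@H]2OC(=O)CC(C)C | target

**Step count**

Total: 22 steps. Longest linear sequence: 21 steps (steps 1–10 and 12–22, from 1 to 38); step 11 is a one-step side branch.

**Steps most likely to fail**

1. Step 17 (Proposed new method). The C8 radical may be quenched by hydrogen transfer, from the dihydropyridine or by a 1,5-shift from C5–H or C2–H, before the slow 7-exo closure, giving open-chain reduced material. The fallback uses the classical tin-hydride chain cyclization of an alkyl halide with β-elimination of the sulfonyl group. It sets out from acid 28, which is coupled with N-hydroxypyridine-2-thione (DIC, CH2Cl2, dark) to the Barton ester F1. Photolysis of F1 with iodoform in benzene should give the primary C8 iodide F2. Syringe-pump addition of Bu3SnH with AIBN to F2 in refluxing benzene (1–2 mM) keeps the hydrogen donor scarce, so that ring closure and loss of PhSO2 can precede reduction. The sequence returns to the route at 31.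

2. Step 13. The ruthenium carbene formed at the C7 vinyl group may not engage the electron-poor, 1,1-disubstituted sulfonylmethyl acrylate, leading to dimerization through the vinyl groups. The fallback builds C7=C11 by olefination and sets out from alcohol 20, bypassing steps 12 and 13.
   - The reagent, methyl 2-[bis(2,2,2-trifluoroethoxy)phosphoryl]-3-(phenylsulfanyl)propanoate F3, is made from methyl bis(2,2,2-trifluoroethyl)phosphonoacetate and chloromethyl phenyl sulfide (NaH, THF).
   - Ozonolysis of 20 (O3, CH2Cl2, −78 °C; PPh3) should give the α-hydroxy aldehyde F4.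
   - Still–Gennari olefination of F4 with F3 (KN(SiMe3)2, 18-crown-6, THF, −78 °C) should give the (E)-γ-hydroxy enoate F5, which lactonizes onto the C6 hydroxyl to the 3-(phenylsulfanylmethyl)butenolide F6.
   - mCPBA (2.2 equiv, CH2Cl2, 0 °C) oxidizes the sulfide and returns to the route at 25.

3. Step 20. Addition of the alkenylchromium reagent to the neopentyl, α-silyloxy aldehyde may be too slow, so that the reagent is lost to protonation or homocoupling. The fallback sets out from aldehyde 33 and uses the smaller allyl nucleophile. Barbier allylation with allyl bromide and In powder in THF/H2O should give the homoallylic alcohol F7. Dess–Martin oxidation gives the β,γ-unsaturated ketone F8. Et3N (catalytic, CH2Cl2) then moves the double bond into conjugation as the (E)-enone, returning to the route at 37.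

**Further compounds**

F1 | step 17 | Barton ester of 28 (O-acyl N-hydroxypyridine-2-thione) | O=C(C[C@@H](O[Si](C)(C)C(C)(C)C)[C@H](C)[C@@](O[Si](CC)(CC)CC)(COc1ccc(OC)cc1)[C@@H](OC(=O)CC(C)C)[C@@H]1OC(=O)C(CS(=O)(=O)c2ccccc2)=C1)ON1C=CC=CC1=S
F2 | step 17 | primary C8 iodide | IC[C@@H](O[Si](C)(C)C(C)(C)C)[C@H](C)[C@@](O[Si](CC)(CC)CC)(COc1ccc(OC)cc1)[C@@H](OC(=O)CC(C)C)[C@@H]1OC(=O)C(CS(=O)(=O)c2ccccc2)=C1
F3 | step 13 | methyl 2-[bis(2,2,2-trifluoroethoxy)phosphoryl]-3-(phenylsulfanyl)propanoate | COC(=O)C(CSc1ccccc1)P(=O)(OCC(F)(F)F)OCC(F)(F)F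
F4 | step 13 | C7 α-hydroxy aldehyde from 20 | COc1ccc(cc1)COCC[C@@H](O[Si](C)(C)C(C)(C)C)[C@H](C)[C@@](O[Si](CC)(CC)CC)(COc1ccc(OC)cc1)[C@@H](OC(=O)CC(C)C)[C@H](O)C=O
F5 | step 13 | (E)-γ-hydroxy enoate | COc1ccc(cc1)COCC[C@@H](O[Si](C)(C)C(C)(C)C)[C@H](C)[C@@](O[Si](CC)(CC)CC)(COc1ccc(OC)cc1)[C@@H](OC(=O)CC(C)C)[C@H](O)/C=C(/CSc1ccccc1)C(=O)OC
F6 | step 13 | 3-(phenylsulfanylmethyl)butenolide | COc1ccc(cc1)COCC[C@@H](O[Si](C)(C)C(C)(C)C)[C@H](C)[C@@](O[Si](CC)(CC)CC)(COc1ccc(OC)cc1)[C@@H](OC(=O)CC(C)C)[C@@H]1OC(=O)C(CSc2ccccc2)=C1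
F7 | step 20 | C2 homoallylic alcohol (C2 epimers) | C=C1C(=O)O[C@@H]2[C@H]1C[C@@H](O[Si](C)(C)C(C)(C)C)[C@H](C)[C@@](O[Si](CC)(CC)CC)(C(O)CC=C)[C@H]2OC(=O)CC(C)C
F8 | step 20 | β,γ-unsaturated C2 ketone | C=C1C(=O)O[C@@H]2[C@H]1C[C@@H](O[Si](C)(C)C(C)(C)C)[C@H](C)[C@@](O[Si](CC)(CC)CC)(C(=O)CC=C)[C@H]2OC(=O)CC(C)C
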